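**Plan**

1. Labdane numbering is used: ring A = C1–C5 with C10, ring B = C5–C10, gem-dimethyl on C4, C20 on C10, C17 on C8, side chain C11–C16 on C9 (target: 5R,9S,10R, 13Z).
2. Enabling feature: once its alkene is moved from C7=C8 to C6=C7, ring B is a cyclohexene whose bonds C5–C10 and C8–C9 flank that alkene, so cutting both opens rings A and B at once to an acyclic deca-1,7,9-triene (C9=C10 enoyl imide, C1–C4 tether through the gem-dimethyl carbon, C5=C6–C7=C8 diene).
3. Further cuts: C12–C13 (alkylborane/enol tosylate coupling), C11=C12 (Wittig), C1–C10 (alkylborane/enol triflate coupling), C5=C6 (Horner–Wadsworth–Emmons).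
4. Forward: the C1–C8 diene chain is built from 2,2-dimethylpent-4-enal, the C9–C11 enoyl imide is joined at C1, one intramolecular Diels–Alder reaction closes rings A and B together, and the C12–C16 side chain is attached last.
5. Stereochemistry: C9 from the chiral bis(oxazoline) ligand on copper; C10 and C5 relative to C9 from the E dienophile and the endo transition state; the C8 centre is erased when the alkene is moved to C7=C8; the 13Z alkene comes from an E-configured enol tosylate coupled with retention.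

Key step: step 8

Assumption: the (S,S) ligand is chosen from the square-planar chelate model, which predicts bond formation at the Re face of C9; if the sense proved opposite, the (R,R) ligand would be used in the same way. Compounds 1, 3, 4, 11, 22, 23 and 24 and all unnumbered reagents are catalogue chemicals.

**Route**

Step 1
Reactants: 1 ethyl acetoacetate
Product: 2 ethyl (2E)-3-{[(trifluoromethyl)sulfonyl]oxy}but-2-enoate (triflate trans to the ester, methyl cis)
Conditions: Tf2O, aq. Me4NOH, hexane, 5 °C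
Reagents that add atoms: trifluoromethanesulfonic anhydride, O=S(=O)(OS(=O)(=O)C(F)(F)F)C(F)(F)F
Why: Enol triflate formation from the non-chelated tetramethylammonium enolate of the β-keto ester should place the triflate trans to the ester, the geometry that later puts C20 cis to C11.

Step 2
Reactants: 3 2,2-dimethylpent-4-enal; 4 triethyl 4-phosphonocrotonate
Product: 5 ethyl (2E,4E)-6,6-dimethylnona-2,4,8-trienoate
Conditions: LiN(SiMe3)2, THF, −78 → 0 °C
Reagents that add atoms: none
Why: Horner–Wadsworth–Emmons olefination of the non-enolisable neopentyl aldehyde with the stabilised crotonate phosphonate anion should form the new C5=C6 bond E and keep C7=C8 E.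

Step 3
Reactants: 5 ethyl (2E,4E)-6,6-dimethylnona-2,4,8-trienoate
Product: 6 (2E,4E)-6,6-dimethylnona-2,4,8-trien-1-ol
Conditions: i-Bu2AlH, CH2Cl2, −78 °C; aq. potassium sodium tartrate
Reagents that add atoms: none
Why: 1,2-Reduction of the dienoate by i-Bu2AlH gives the dienyl alcohol and leaves the three alkenes untouched.

Step 4
Reactants: 6 (2E,4E)-6,6-dimethylnona-2,4,8-trien-1-ol
Product: 7 tert-butyl{[(2E,4E)-6,6-dimethylnona-2,4,8-trien-1-yl]oxy}dimethylsilane
Conditions: TBSCl, imidazole, CH2Cl2, 0 °C → rt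
Reagents that add atoms: tert-butyldimethylsilyl chloride, CC(C)(C)[Si](C)(C)Cl
Why: Imidazole-mediated silylation of the primary allylic alcohol masks the C17 oxygen for the borane, hydroxide and Lewis acid steps that follow.

Step 5
Reactants: 7 tert-butyl{[(2E,4E)-6,6-dimethylnona-2,4,8-trien-1-yl]oxy}dimethylsilane; 2 ethyl (2E)-3-{[(trifluoromethyl)sulfonyl]oxy}but-2-enoate
Product: 9 ethyl (2E,8E,10E)-12-{[tert-butyl(dimethyl)silyl]oxy}-3,7,7-trimethyldodeca-2,8,10-trienoate, via B-alkyl-9-BBN adduct 8 (not isolated)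
Conditions: 9-BBN, THF, 0 °C → rt; then 2, Pd(dppf)Cl2 (5 mol %), K3PO4 (3 M aq.), DMF, rt
Reagents that add atoms: none
Why: Anti-Markovnikov hydroboration by 9-BBN is selective for the monosubstituted terminal alkene over the hindered 1,4-disubstituted diene, and the sp3–sp2 Suzuki–Miyaura coupling with the enol triflate proceeds with retention, forming C1–C10 with the E trisubstituted enoate.

Step 6
Reactants: 9 ethyl (2E,8E,10E)-12-{[tert-butyl(dimethyl)silyl]oxy}-3,7,7-trimethyldodeca-2,8,10-trienoate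
Product: 10 (2E,8E,10E)-12-{[tert-butyl(dimethyl)silyl]oxy}-3,7,7-trimethyldodeca-2,8,10-trienoic acid
Conditions: LiOH·H2O, THF/MeOH/H2O, 45 °C; then 0.5 M HCl to pH 4, 0 °C
Reagents that add atoms: lithium hydroxide, [Li+].[OH-]
Why: Saponification of the ethyl ester leaves the silyl ether and the alkene geometries intact, and the cold, mild acidification avoids loss of the allylic silyl group.

Step 7
Reactants: 10 (2E,8E,10E)-12-{[tert-butyl(dimethyl)silyl]oxy}-3,7,7-trimethyldodeca-2,8,10-trienoic acid; 11 oxazolidin-2-one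
Product: 13 3-[(2E,8E,10E)-12-{[tert-butyl(dimethyl)silyl]oxy}-3,7,7-trimethyldodeca-2,8,10-trienoyl]-1,3-oxazolidin-2-one, via mixed pivalic anhydride 12 (not isolated)
Conditions: t-BuCOCl, Et3N, THF, −78 → 0 °C; then 11/n-BuLi, THF, −78 → 0 °C
Reagents that add atoms: none
Why: N-Acylation of lithiated oxazolidin-2-one by the mixed anhydride occurs at the less hindered enoyl carbonyl, and the low temperature avoids deconjugation or E/Z isomerisation of the β,β-disubstituted enoyl unit.

Step 8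
Reactants: 13 3-[(2E,8E,10E)-12-{[tert-butyl(dimethyl)silyl]oxy}-3,7,7-trimethyldodeca-2,8,10-trienoyl]-1,3-oxazolidin-2-one
Product: 14 3-{[(1R,2R,4aR,8aR)-2-({[tert-butyl(dimethyl)silyl]oxy}methyl)-5,5,8a-trimethyl-1,2,4a,5,6,7,8,8a-octahydronaphthalen-1-yl]carbonyl}-1,3-oxazolidin-2-one (trans-fused; C11, C17 and C20 on one face; C6=C7 alkene)
Conditions: [Cu((S,S)-t-Bu-box)](SbF6)2 (15 mol %; ligand = 2,2'-(propane-2,2-diyl)bis[(4S)-4-tert-butyl-4,5-dihydro-1,3-oxazole]), CH2Cl2, 25 °C
Reagents that add atoms: none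
Why: Two-point binding of the imide carbonyls to the cationic divalent copper centre holds the enoyl group s-cis and lowers its LUMO, and the tethered diene then adds across C9=C10 in a concerted, asynchronous [4+2] cycloaddition that forms C8–C9 and C5–C10. The closest known reaction types are the enantioselective intramolecular Diels–Alder reaction of (E,E,E)-trienoyl oxazolidinones under this copper bis(oxazoline) catalyst and the Lewis acid-promoted endo cyclisation of 2,8,10-trienoates to trans-decalins; the β-methyl group makes the dienophile trisubstituted, so a long reaction time and a high catalyst loading are planned. Ring B closes as the cyclohexene of the cycloaddition, and ring A closes at the same time through the tether C1–C4 that links the dienophile carbon C10 to the diene terminus C5 (type 1 mode, six-membered carbocycle). C9 is set by the ligand, whose tert-butyl group covers the Si face of C9 in the square-planar chelate so that C8 bonds to the Re face; C10 follows from C9 through the E geometry of the dienophile (C11 cis to C20); C5 and the temporary centre C8 follow from the endo transition state and the E,E diene (H5 trans to C20, hence the trans fusion, and C17 cis to C11). The step needs facial and endo selectivity: the first rests on the rigid chelate, the second on the Lewis acid-enhanced preference for the carbonyl-endo transition state, helped by the gem-dimethyl group on C4, which favours the folded conformer.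

Step 9
Reactants: 14 3-{[(1R,2R,4aR,8aR)-2-({[tert-butyl(dimethyl)silyl]oxy}methyl)-5,5,8a-trimethyl-1,2,4a,5,6,7,8,8a-octahydronaphthalen-1-yl]carbonyl}-1,3-oxazolidin-2-one
Product: 16 (3aR,5aR,9aR,9bR)-6,6,9a-trimethyl-3a,5a,6,7,8,9,9a,9b-octahydronaphtho[1,2-c]furan-1(3H)-one (cis-fused γ-lactone, C11 carbonyl, C17–O), via hydroxy imide 15 (not isolated)
Conditions: Bu4NF, THF, 0 °C → rt; aq. NH4Cl
Reagents that add atoms: none
Why: Fluoride-induced desilylation frees the C17 alkoxide, which sits cis to the imide on the neighbouring carbon and should acylate itself by 5-exo-trig attack on the exocyclic carbonyl (lactonisation with release of oxazolidin-2-one).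

Step 10
Reactants: 16 (3aR,5aR,9aR,9bR)-6,6,9a-trimethyl-3a,5a,6,7,8,9,9a,9b-octahydronaphtho[1,2-c]furan-1(3H)-one
Product: 17 (3aR,5aR,9aR,9bR)-6,6,9a-trimethyl-1,3,3a,5a,6,7,8,9,9a,9b-decahydronaphtho[1,2-c]furan-1-ol (lactol, both C11 epimers)
Conditions: i-Bu2AlH, CH2Cl2, −78 °C
Reagents that add atoms: none
Why: Partial reduction of the γ-lactone by i-Bu2AlH stops at the lactol because the tetrahedral aluminium alkoxide is stable at −78 °C.

Step 11
Reactants: 17 (3aR,5aR,9aR,9bR)-6,6,9a-trimethyl-1,3,3a,5a,6,7,8,9,9a,9b-decahydronaphtho[1,2-c]furan-1-ol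
Product: 18 [(1R,2R,4aR,8aS)-1-ethenyl-5,5,8a-trimethyl-1,2,4a,5,6,7,8,8a-octahydronaphthalen-2-yl]methanol
Conditions: Ph3PCH3Br, KOt-Bu, THF, 0 → 50 °C
Reagents that add atoms: methyltriphenylphosphonium bromide, C[P+](c1ccccc1)(c1ccccc1)c1ccccc1.[Br-]
Why: Wittig methylenation of the open hydroxy aldehyde form of the lactol by excess Ph3P=CH2 installs C12 and releases C17–OH, and C9 should keep its configuration because addition of the non-stabilised ylide is faster than enolisation of the hindered aldehyde.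

Step 12
Reactants: 18 [(1R,2R,4aR,8aS)-1-ethenyl-5,5,8a-trimethyl-1,2,4a,5,6,7,8,8a-octahydronaphthalen-2-yl]methanol
Product: 20 (1S,4aR,8aR)-1-ethenyl-5,5,8a-trimethyl-1,4,4a,5,6,7,8,8a-octahydronaphthalene-2-carbaldehyde, via deconjugated aldehyde 19 (not isolated)
Conditions: Dess–Martin periodinane, NaHCO3, CH2Cl2, 0 °C → rt; then DBU (0.3 equiv), rt
Reagents that add atoms: none
Why: Dess–Martin oxidation gives the β,γ-unsaturated aldehyde, and DBU then moves the alkene into conjugation through the extended enolate (deprotonation at C8, protonation at C6), which removes the C8 centre and gives the trisubstituted C7=C8 enal, while C9–H is not acidic and stays as set.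

Step 13
Reactants: 20 (1S,4aR,8aR)-1-ethenyl-5,5,8a-trimethyl-1,4,4a,5,6,7,8,8a-octahydronaphthalene-2-carbaldehyde
Product: 21 [(1S,4aR,8aR)-1-ethenyl-5,5,8a-trimethyl-1,4,4a,5,6,7,8,8a-octahydronaphthalen-2-yl]methanol
Conditions: NaBH4, CeCl3·7H2O, MeOH, −40 °C
Reagents that add atoms: none
Why: Luche reduction delivers hydride 1,2 to the enal and gives the primary allylic alcohol at C17 without touching the vinyl group.

Step 14
Reactants: 22 acetoxyacetyl chloride; 23 2,2-dimethyl-1,3-dioxane-4,6-dione (Meldrum's acid); 24 2-(trimethylsilyl)ethanol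
Product: 26 2-(trimethylsilyl)ethyl 4-(acetyloxy)-3-oxobutanoate, via acyl Meldrum's acid 25 (not isolated)
Conditions: pyridine, CH2Cl2, 0 °C → rt; then 24, toluene, 110 °C
Reagents that add atoms: none
Why: C-Acylation of Meldrum's acid followed by thermal loss of acetone and CO2 through the acylketene and its capture by the alcohol is the standard β-keto ester synthesis, and it brings in the C16 acetate from the start.

Step 15
Reactants: 26 2-(trimethylsilyl)ethyl 4-(acetyloxy)-3-oxobutanoate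
Product: 27 2-(trimethylsilyl)ethyl (2E)-4-(acetyloxy)-3-{[(4-methylphenyl)sulfonyl]oxy}but-2-enoate (tosylate trans to the ester, acetoxymethyl cis)
Conditions: TsCl, N-methylimidazole, Et3N, MeCN, −10 °C
Reagents that add atoms: 4-methylbenzenesulfonyl chloride, Cc1ccc(cc1)S(=O)(=O)Cl
Why: Enol tosylation of the β-keto ester through the N-sulfonylimidazolium salt under non-chelating amine conditions is E-selective, and the anhydrous base spares the acetate.

Step 16
Reactants: 21 [(1S,4aR,8aR)-1-ethenyl-5,5,8a-trimethyl-1,4,4a,5,6,7,8,8a-octahydronaphthalen-2-yl]methanol; 27 2-(trimethylsilyl)ethyl (2E)-4-(acetyloxy)-3-{[(4-methylphenyl)sulfonyl]oxy}but-2-enoate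
Product: 29 2-(trimethylsilyl)ethyl (2Z)-3-[(acetyloxy)methyl]-5-[(1S,4aR,8aR)-2-(hydroxymethyl)-5,5,8a-trimethyl-1,4,4a,5,6,7,8,8a-octahydronaphthalen-1-yl]pent-2-enoate, via bis(9-BBN) adduct 28 (not isolated)
Conditions: 9-BBN (2.3 equiv), THF, 0 → 40 °C; then 27, Pd(OAc)2 (5 mol %), SPhos (10 mol %), K3PO4·H2O, THF/DMF, 40 °C
Reagents that add atoms: none
Why: 9-BBN first caps C17–OH as the borinate and then hydroborates the vinyl group at C12 (the trisubstituted C7=C8 alkene is inert), and the sp3–sp2 Suzuki–Miyaura coupling with the enol tosylate proceeds with retention, so the 13Z geometry is set with the acetate already in place and no γ-hydroxy ester that could lactonise is ever formed.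

Step 17
Reactants: 29 2-(trimethylsilyl)ethyl (2Z)-3-[(acetyloxy)methyl]-5-[(1S,4aR,8aR)-2-(hydroxymethyl)-5,5,8a-trimethyl-1,4,4a,5,6,7,8,8a-octahydronaphthalen-1-yl]pent-2-enoate
Product: 30 (2Z)-3-[(acetyloxy)methyl]-5-[(1S,4aR,8aR)-2-(hydroxymethyl)-5,5,8a-trimethyl-1,4,4a,5,6,7,8,8a-octahydronaphthalen-1-yl]pent-2-enoic acid (CNP0276022.2)
Conditions: TASF, DMF, 0 °C → rt; then aq. NaH2PO4 (pH 4)
Reagents that add atoms: none
Why: Fluoride attacks silicon and the 2-(trimethylsilyl)ethyl ester fragments by β-elimination to the carboxylate, ethene and Me3SiF under conditions that should leave the acetate and the allylic alcohol untouched, and mild acidification gives the acid.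

**Compound list**

1 | ethyl acetoacetate | CCOC(=O)CC(C)=O | starting material
2 | ethyl (2E)-3-{[(trifluoromethyl)sulfonyl]oxy}but-2-enoate | CCOC(=O)/C=C(\C)OS(=O)(=O)C(F)(F)F | intermediate
3 | 2,2-dimethylpent-4-enal | O=CC(C)(C)CC=C | starting material
4 | triethyl 4-phosphonocrotonate | CCOC(=O)/C=C/CP(=O)(OCC)OCC | starting material
5 | ethyl (2E,4E)-6,6-dimethylnona-2,4,8-trienoate | CCOC(=O)/C=C/C=C/C(C)(C)CC=C | intermediate
6 | (2E,4E)-6,6-dimethylnona-2,4,8-trien-1-ol | OC/C=C/C=C/C(C)(C)CC=C | intermediate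
7 | tert-butyl{[(2E,4E)-6,6-dimethylnona-2,4,8-trien-1-yl]oxy}dimethylsilane | CC(C)(C)[Si](C)(C)OC/C=C/C=C/C(C)(C)CC=C | intermediate
8 | 9-[(5E,7E)-9-{[tert-butyl(dimethyl)silyl]oxy}-4,4-dimethylnona-5,7-dien-1-yl]-9-borabicyclo[3.3.1]nonane (formed in situ) | CC(C)(C)[Si](C)(C)OC/C=C/C=C/C(C)(C)CCCB1C2CCCC1CCC2 | intermediate
9 | ethyl (2E,8E,10E)-12-{[tert-butyl(dimethyl)silyl]oxy}-3,7,7-trimethyldodeca-2,8,10-trienoate | CCOC(=O)/C=C(\C)CCCC(C)(C)/C=C/C=C/CO[Si](C)(C)C(C)(C)C | intermediate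
10 | (2E,8E,10E)-12-{[tert-butyl(dimethyl)silyl]oxy}-3,7,7-trimethyldodeca-2,8,10-trienoic acid | OC(=O)/C=C(\C)CCCC(C)(C)/C=C/C=C/CO[Si](C)(C)C(C)(C)C | intermediate
11 | oxazolidin-2-one | O=C1NCCO1 | starting material
12 | mixed anhydride of acid 10 with pivalic acid (formed in situ) | CC(C)(C)C(=O)OC(=O)/C=C(\C)CCCC(C)(C)/C=C/C=C/CO[Si](C)(C)C(C)(C)C | intermediate
13 | 3-[(2E,8E,10E)-12-{[tert-butyl(dimethyl)silyl]oxy}-3,7,7-trimethyldodeca-2,8,10-trienoyl]-1,3-oxazolidin-2-one | O=C1OCCN1C(=O)/C=C(\C)CCCC(C)(C)/C=C/C=C/CO[Si](C)(C)C(C)(C)C | intermediate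
14 | 3-{[(1R,2R,4aR,8aR)-2-({[tert-butyl(dimethyl)silyl]oxy}methyl)-5,5,8a-trimethyl-1,2,4a,5,6,7,8,8a-octahydronaphthalen-1-yl]carbonyl}-1,3-oxazolidin-2-one | O=C1OCCN1C(=O)[C@@H]2[C@H](CO[Si](C)(C)C(C)(C)C)C=C[C@@H]3C(C)(C)CCC[C@@]23C | intermediate
15 | 3-{[(1R,2R,4aR,8aR)-2-(hydroxymethyl)-5,5,8a-trimethyl-1,2,4a,5,6,7,8,8a-octahydronaphthalen-1-yl]carbonyl}-1,3-oxazolidin-2-one (formed in situ) | O=C1OCCN1C(=O)[C@@H]2[C@H](CO)C=C[C@@H]3C(C)(C)CCC[C@@]23C | intermediate
16 | (3aR,5aR,9aR,9bR)-6,6,9a-trimethyl-3a,5a,6,7,8,9,9a,9b-octahydronaphtho[1,2-c]furan-1(3H)-one | O=C1[C@@H]2[C@H](CO1)C=C[C@@H]3C(C)(C)CCC[C@@]23C | intermediate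
17 | (3aR,5aR,9aR,9bR)-6,6,9a-trimethyl-1,3,3a,5a,6,7,8,9,9a,9b-decahydronaphtho[1,2-c]furan-1-ol (both C1 epimers) | OC1[C@@H]2[C@H](CO1)C=C[C@@H]3C(C)(C)CCC[C@@]23C | intermediate
18 | [(1R,2R,4aR,8aS)-1-ethenyl-5,5,8a-trimethyl-1,2,4a,5,6,7,8,8a-octahydronaphthalen-2-yl]methanol | C=C[C@@H]1[C@H](CO)C=C[C@@H]2C(C)(C)CCC[C@@]12C | intermediate
19 | (1R,2R,4aR,8aS)-1-ethenyl-5,5,8a-trimethyl-1,2,4a,5,6,7,8,8a-octahydronaphthalene-2-carbaldehyde (formed in situ) | C=C[C@@H]1[C@H](C=O)C=C[C@@H]2C(C)(C)CCC[C@@]12C | intermediate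
20 | (1S,4aR,8aR)-1-ethenyl-5,5,8a-trimethyl-1,4,4a,5,6,7,8,8a-octahydronaphthalene-2-carbaldehyde | C=C[C@@H]1C(C=O)=CC[C@@H]2C(C)(C)CCC[C@@]12C | intermediate
21 | [(1S,4aR,8aR)-1-ethenyl-5,5,8a-trimethyl-1,4,4a,5,6,7,8,8a-octahydronaphthalen-2-yl]methanol | C=C[C@@H]1C(CO)=CC[C@@H]2C(C)(C)CCC[C@@]12C | intermediate
22 | acetoxyacetyl chloride | CC(=O)OCC(Cl)=O | starting material
23 | 2,2-dimethyl-1,3-dioxane-4,6-dione (Meldrum's acid) | CC1(C)OC(=O)CC(=O)O1 | starting material
24 | 2-(trimethylsilyl)ethanol | C[Si](C)(C)CCO | starting material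
25 | 5-[2-(acetyloxy)-1-hydroxyethylidene]-2,2-dimethyl-1,3-dioxane-4,6-dione (formed in situ) | CC(=O)OCC(O)=C1C(=O)OC(C)(C)OC1=O | intermediate
26 | 2-(trimethylsilyl)ethyl 4-(acetyloxy)-3-oxobutanoate | CC(=O)OCC(=O)CC(=O)OCC[Si](C)(C)C | intermediate
27 | 2-(trimethylsilyl)ethyl (2E)-4-(acetyloxy)-3-{[(4-methylphenyl)sulfonyl]oxy}but-2-enoate | CC(=O)OC/C(=C\C(=O)OCC[Si](C)(C)C)OS(=O)(=O)c1ccc(C)cc1 | intermediate
28 | C12-(9-BBN) alkylborane of 21 with C17–O–(9-BBN) borinate (formed in situ) | B1(C2CCCC1CCC2)CC[C@@H]3C(COB4C5CCCC4CCC5)=CC[C@@H]6C(C)(C)CCC[C@@]36C | intermediate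
29 | 2-(trimethylsilyl)ethyl (2Z)-3-[(acetyloxy)methyl]-5-[(1S,4aR,8aR)-2-(hydroxymethyl)-5,5,8a-trimethyl-1,4,4a,5,6,7,8,8a-octahydronaphthalen-1-yl]pent-2-enoate | CC(=O)OC/C(=C\C(=O)OCC[Si](C)(C)C)CC[C@@H]1C(CO)=CC[C@@H]2C(C)(C)CCC[C@@]12C | intermediate
30 | (2Z)-3-[(acetyloxy)methyl]-5-[(1S,4aR,8aR)-2-(hydroxymethyl)-5,5,8a-trimethyl-1,4,4a,5,6,7,8,8a-octahydronaphthalen-1-yl]pent-2-enoic acid | CC(=O)OC/C(=C\C(=O)O)CC[C@@H]1C(CO)=CC[C@@H]2C(C)(C)CCC[C@@]12C | target

**Step count and risks**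

Total: 17 steps. Longest linear sequence: 14 steps (steps 2–13, 16 and 17, from aldehyde 3); steps 1 and 14–15 are side branches.

Step 8. The β-methyl group makes the dienophile trisubstituted, so the cycloaddition may be slow enough for the catalyst to decay, and the methyl group, which must sit under the diene in the endo transition state, may erode endo or facial selectivity. The fallback replaces catalyst control by a covalently bound auxiliary and a stoichiometric Lewis acid. It sets out from acid 10: the mixed pivalic anhydride is condensed with lithiated (4R)-4-benzyloxazolidin-2-one to give (4R)-4-benzyl-3-[(2E,8E,10E)-12-{[tert-butyl(dimethyl)silyl]oxy}-3,7,7-trimethyldodeca-2,8,10-trienoyl]-1,3-oxazolidin-2-one F1. Me2AlCl (1.4 equiv, CH2Cl2, −30 → 0 °C) should form the cationic aluminium chelate, in which the benzyl group covers the Si face of C9, and give the endo cycloadduct (4R)-4-benzyl-3-{[(1R,2R,4aR,8aR)-2-({[tert-butyl(dimethyl)silyl]oxy}methyl)-5,5,8a-trimethyl-1,2,4a,5,6,7,8,8a-octahydronaphthalen-1-yl]carbonyl}-1,3-oxazolidin-2-one F2; minor diastereomers can be removed by chromatography. Treatment of F2 with Bu4NF as in step 9 expels the auxiliary, and the route is rejoined at lactone 16.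

Step 16. Zerovalent palladium may ionise the allylic acetate, transmetalation of the hindered alkylborane may be slow, or the β-sulfonyloxy enoate may lose its geometry during coupling. The fallback fixes the C13=C14 geometry in a ring and opens it afterwards. It sets out from alcohol 21: TBSCl and imidazole give tert-butyl{[(1S,4aR,8aR)-1-ethenyl-5,5,8a-trimethyl-1,4,4a,5,6,7,8,8a-octahydronaphthalen-2-yl]methoxy}dimethylsilane F3. Hydroboration with 9-BBN and coupling with 4-bromofuran-2(5H)-one (Pd(dppf)Cl2, K3PO4, DMF) give the butenolide 4-{2-[(1S,4aR,8aR)-2-({[tert-butyl(dimethyl)silyl]oxy}methyl)-5,5,8a-trimethyl-1,4,4a,5,6,7,8,8a-octahydronaphthalen-1-yl]ethyl}furan-2(5H)-one F4. The lactone is opened with KOH (1.05 equiv, THF/H2O) and the dried potassium carboxylate is alkylated with Me3SiCH2CH2OCH2Cl and at once acetylated (Ac2O, pyridine, 4-(dimethylamino)pyridine, 0 °C), so that the hydroxyl is capped before it can close the ring again. This should give {[2-(trimethylsilyl)ethoxy]methyl} (2Z)-3-[(acetyloxy)methyl]-5-[(1S,4aR,8aR)-2-({[tert-butyl(dimethyl)silyl]oxy}methyl)-5,5,8a-trimethyl-1,4,4a,5,6,7,8,8a-octahydronaphthalen-1-yl]pent-2-enoate F5; material that relactonises returns as F4 and is recycled. HF·pyridine in THF then cleaves the silyl ether and the acetal ester, and the route is rejoined at the target 30.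

Step 11. The lactol may open only sluggishly under the basic ylide conditions, and the exposed, hindered aldehyde may epimerise at C9 or condense before it is methylenated. The fallback uses the free aldehyde and a non-basic methylenation. It sets out from cycloadduct 14: LiBH4 (THF, MeOH, 0 °C) cleaves the imide reductively to [(1R,2R,4aR,8aR)-2-({[tert-butyl(dimethyl)silyl]oxy}methyl)-5,5,8a-trimethyl-1,2,4a,5,6,7,8,8a-octahydronaphthalen-1-yl]methanol F6. Dess–Martin oxidation gives (1R,2R,4aR,8aR)-2-({[tert-butyl(dimethyl)silyl]oxy}methyl)-5,5,8a-trimethyl-1,2,4a,5,6,7,8,8a-octahydronaphthalene-1-carbaldehyde F7. Zn/CH2Br2/TiCl4 (THF/CH2Cl2, 0 °C) methylenates it to tert-butyl{[(1R,2R,4aR,8aS)-1-ethenyl-5,5,8a-trimethyl-1,2,4a,5,6,7,8,8a-octahydronaphthalen-2-yl]methoxy}dimethylsilane F8. Bu4NF then removes the silyl group, and the route is rejoined at alcohol 18.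

**Further compounds**

F1 | step 8 | (4R)-4-benzyl-3-[(2E,8E,10E)-12-{[tert-butyl(dimethyl)silyl]oxy}-3,7,7-trimethyldodeca-2,8,10-trienoyl]-1,3-oxazolidin-2-one | O=C1OC[C@@H](Cc2ccccc2)N1C(=O)/C=C(\C)CCCC(C)(C)/C=C/C=C/CO[Si](C)(C)C(C)(C)C
F2 | step 8 | (4R)-4-benzyl-3-{[(1R,2R,4aR,8aR)-2-({[tert-butyl(dimethyl)silyl]oxy}methyl)-5,5,8a-trimethyl-1,2,4a,5,6,7,8,8a-octahydronaphthalen-1-yl]carbonyl}-1,3-oxazolidin-2-one | O=C1OC[C@@H](Cc2ccccc2)N1C(=O)[C@@H]3[C@H](CO[Si](C)(C)C(C)(C)C)C=C[C@@H]4C(C)(C)CCC[C@@]34C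
F3 | step 16 | tert-butyl{[(1S,4aR,8aR)-1-ethenyl-5,5,8a-trimethyl-1,4,4a,5,6,7,8,8a-octahydronaphthalen-2-yl]methoxy}dimethylsilane | C=C[C@@H]1C(CO[Si](C)(C)C(C)(C)C)=CC[C@@H]2C(C)(C)CCC[C@@]12C
F4 | step 16 | 4-{2-[(1S,4aR,8aR)-2-({[tert-butyl(dimethyl)silyl]oxy}methyl)-5,5,8a-trimethyl-1,4,4a,5,6,7,8,8a-octahydronaphthalen-1-yl]ethyl}furan-2(5H)-one | O=C1OCC(CC[C@@H]2C(CO[Si](C)(C)C(C)(C)C)=CC[C@@H]3C(C)(C)CCC[C@@]23C)=C1
F5 | step 16 | {[2-(trimethylsilyl)ethoxy]methyl} (2Z)-3-[(acetyloxy)methyl]-5-[(1S,4aR,8aR)-2-({[tert-butyl(dimethyl)silyl]oxy}methyl)-5,5,8a-trimethyl-1,4,4a,5,6,7,8,8a-octahydronaphthalen-1-yl]pent-2-enoate | CC(=O)OC/C(=C\C(=O)OCOCC[Si](C)(C)C)CC[C@@H]1C(CO[Si](C)(C)C(C)(C)C)=CC[C@@H]2C(C)(C)CCC[C@@]12C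
F6 | step 11 | [(1R,2R,4aR,8aR)-2-({[tert-butyl(dimethyl)silyl]oxy}methyl)-5,5,8a-trimethyl-1,2,4a,5,6,7,8,8a-octahydronaphthalen-1-yl]methanol | OC[C@@H]1[C@H](CO[Si](C)(C)C(C)(C)C)C=C[C@@H]2C(C)(C)CCC[C@@]12C
F7 | step 11 | (1R,2R,4aR,8aR)-2-({[tert-butyl(dimethyl)silyl]oxy}methyl)-5,5,8a-trimethyl-1,2,4a,5,6,7,8,8a-octahydronaphthalene-1-carbaldehyde | O=C[C@@H]1[C@H](CO[Si](C)(C)C(C)(C)C)C=C[C@@H]2C(C)(C)CCC[C@@]12C
F8 | step 11 | tert-butyl{[(1R,2R,4aR,8aS)-1-ethenyl-5,5,8a-trimethyl-1,2,4a,5,6,7,8,8a-octahydronaphthalen-2-yl]methoxy}dimethylsilane | C=C[C@@H]1[C@H](CO[Si](C)(C)C(C)(C)C)C=C[C@@H]2C(C)(C)CCC[C@@]12C
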